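At 20.0 min, the last reading of cedar, the columns close a reagent account, and the runs so far stand here:

| setting | cedar | ash | south-west | north-west |
|---|---|---|---|---|
| substrate | 0.10 M | 0.10 M | 0.10 M | 0.10 M |
| reagent | 1.2 equiv | 4.6 equiv | 1.00 equiv | 3.00 equiv |
| remark | run made earlier | run made earlier |  |  |
| time |  |  | 20 min | 20 min |

| run | time / min | double product / % | side product B / % | tris adduct / % | substrate / % | side product A / % |
|---|---|---|---|---|---|---|
| cedar | 1.50 | 18.4 | 26.9 | 9.6 | 18.1 | 20.3 |
| cedar | 4.00 | 11.6 | 32.2 | 10.5 | 13.4 | 35.1 |
| cedar | 8.00 | 7.1 | 32.0 | 8.9 | 7.5 | 43.5 |
| cedar | 20.0 | 3.4 | 31.7 | 10.5 | 3.9 | 50.0 |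
| ash | 2.50 | 1.8 | 3.1 | 94.9 | 0.3 | 2.4 |
| ash | 8.00 | 0 | 3.8 | 95.3 | 0 | 2.7 |
| ash | 12.0 | 0 | 2.9 | 93.9 | 0.3 | 0.6 |
| ash | 20.0 | 0.8 | 1.4 | 93.9 | 0 | 3.6 |

(scatter of a reading: 1 percentage point)

- a species is counted by the substrate in it: one side product A counts as two
- the numbers in the tables scatter with a standard deviation of 1 percentage point

- which of these there is most of at the end, counted by the substrate in it, south-west (double product / tris adduct / side product B / substrate / side product A)
- which of these there is most of at the end, counted by the substrate in it, north-west (double product / tris adduct / side product B / substrate / side product A)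
- final amount of the leader among these, as a percentage of the substrate charged, in south-west
- final amount of the leader among these, as a percentage of the substrate charged, in north-west

In that account each side product B, and each substrate inside side product A, carries one reagent, a double product 2 and a tris adduct 3. The sum in cedar is 120% of the substrate charged, which matches the 1.2 equiv of reagent charged. Subtracting the substrate account removes time and both side products. Cedar then reads 20 points on 2[tris adduct] + [double product] − [substrate]. That sum plus reagent left is the reagent gap, and it should equal the reagent charged above one equivalent, here 20.0 points.

Two chemists argue over south-west, charged 1.00 equiv. One copies cedar: side product A near 50.0%, substrate near 3.9%. The other, whose reckoning this is, treats reagent as the limiting reagent with 0 left, so the gap is 0 and [substrate] must equal 2[tris adduct] + [double product], which the copy does not satisfy. Cedar's tris adduct averages 9.88%. Assuming it scales with the square of the charge, south-west gets 6.86%. With double product consumed, substrate is 13.7%. Keeping side product B at cedar's 31.7%, side product A is 47.7%.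

For north-west, charged 3.00 equiv, let L be side products A and B together. Taking substrate and double product as gone, tris adduct is what L leaves of the substrate charged, and the gap makes reagent left 2L. Assuming L goes inversely with the reagent charged beyond 2 equivalents, ash's mean L gives 13.3% for north-west, so tris adduct is 86.7%.

The forecast gives side product A at 47% (41% to 52%) in south-west and tris adduct at 91% (86% to 94%) in north-west, where it judges that “reagent is sufficient”; that north-west figure is higher than this reckoning's.

South-west ends with side product A at 46.9% and substrate at 13.1%, reagent 0%. North-west ends with tris adduct at 88.3%, reagent 7.79% of its own charge.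

    reagent + double product → tris adduct (k = 0.817 /M/s)
    reagent + first product → double product (k = 2.11 /M/s)
    substrate + double product → side product A (k = 0.201 /M/s)
    double product → over-reaction product (k = 2.39 × 10⁻⁵ /s)
    first product → side product B (k = 0.0261 /s)
    substrate + reagent → first product (k = 1.41 /M/s)

Cedar's gap of 20 points stands above south-west's by 21 points. The copy of cedar keeps its ground for side product A, which stays within 6 points of south-west between 0.878 equiv and 1.46 equiv. A neighbour of north-west charged 0.750 equiv has a gap of −24 points when carried from cedar, and its scaled tris adduct of 3.86% gives substrate 32.2%. That flask ends with reagent 0%, tris adduct 2.94% and substrate 30.9%.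

Readings and results were computed from invented constants.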